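## Structural features

The target is a γ-butyrolactone (ring A: O1, C2 carbonyl, C3, C4, C5) with two benzyl groups. C3 is joined through the methylene C7 to a 4-hydroxy-3-methoxyphenyl ring (ring B), and C4 through the methylene C7' to a 3-hydroxy-4-methoxyphenyl ring (ring C). C3 and C4 are the only stereocentres; they are adjacent, both R, and their benzyl groups are trans. C3 lies α to the lactone carbonyl and can be equilibrated towards the more stable trans arrangement, so the task that cannot be avoided is the absolute configuration at C4, whose three carbon substituents (C3, C5, C7') differ only at a distance. Rings B and C are constitutional isomers (hydroxy and methoxy exchanged), so each must come from its own labelled building block. The fragile points are the free phenols (oxidation, and quinone methide formation at ring B under base), the electron-rich arenes (electrophiles and one-electron oxidants) and the lactone (hydrolysis and C3 epimerisation under base). The feature used is that C7 and C7' are benzylic CH2 carbons placed 1,4 across the C3–C4 bond: a bond drawn between them turns C3, C4, C7' and C7 into a 1,2-diarylcyclobutane, the [2+2] adduct of the C7=C3 alkene of a ferulate and the C7'=C4 alkene of an isoferulyl alcohol derivative. That extra bond is strained and benzylic at both ends, so it can be removed again by hydrogenolysis; the real difficulty is to form the adduct cross-selectively in one absolute sense and then to cut exactly one of its four ring bonds.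

## Logic of the disconnections

The first cut is the acyl bond C2–O1 of 11, which leads to the γ-hydroxy ester 10 and, with the C5 oxygen capped by silicon, to 9. A γ-hydroxy ester closes readily under acid, so the ring need not be carried through the earlier steps, and an open chain is what the ring scission below delivers. The gain is one ring fewer, with C2 and C5 at the ester and alcohol oxidation levels of the two alkene partners. The forward step must avoid base, because C3 is epimerisable and ring B can form a quinone methide.

Next a bond is added, in the retrosynthetic sense, between C7 and C7', and both phenols are capped as benzyl ethers; this leads through 8 to the all-trans cyclobutane 7. The cut is placed here because it turns two acyclic stereocentres with remote differences into ring stereocentres of a cycloadduct, with both arenes already on the correct carbons. The demand on the forward step is that hydrogenolysis breaks only C7–C7' and leaves C3–C7, C4–C7' and C3–C4 intact. The ester and the oxymethyl group are trans on the four-membered ring, so lactonisation cannot occur before the scission, and the order of events is enforced by the structure.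

The cyclobutane 7 is then cut at C3–C4 and C7–C7' into the enoate 2 and the silyl-protected cinnamyl alcohol 6. Two achiral, flat E-alkenes replace a ring with four stereocentres, and each carries one of the isomeric arenes. The forward step must be cross-selective, head-to-head, and face-selective at C3, with C4 following C3 in a trans sense. Only 2 has a carbonyl group that can bind a Lewis acid, which is what differentiates the partners.

The alkene 6 is cut at the bond between ring C and C7' into the aryl bromide 4 and the alkenylboronate 5. This cut brings the E geometry and the silyl ether in ready-made and avoids an ester reduction and a separate silylation. The forward coupling must retain the alkene geometry and tolerate the silyl ether.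

Finally the O–benzyl bonds of 4 and 2 are cut to the phenols 3 and 1. Benzyl is chosen because it removes the acidic protons that would destroy the Lewis acid, is a weak Lewis base, and leaves in the same hydrogenolysis that cuts the ring bond. The forward steps are simple O-alkylations.

## Other disconnections considered

Alternative 1: The cuts are the two exocyclic bonds C4–C7' and C3–C7; the lactone carbons come from the chiral butenolide (5R)-5-(menthyloxy)furan-2(5H)-one A1. In the forward sense the lithium salt of the dithioacetal [3-(benzyloxy)-4-methoxyphenyl]bis(phenylsulfanyl)methane A2 would add to C4 of A1 anti to the menthyloxy group. The lactone enolate would then be alkylated at C3 by 4-(benzyloxy)-3-methoxybenzyl bromide A3 anti to the new C4 substituent, giving the 3,4-trans-4,5-trans adduct A4 in one pot.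
- In its favour: both stereocentres are set by a resident acetal stereocentre through thermal two-electron steps of predictable sense; each arene arrives on its own reagent; the trans relationship is formed directly; no ring has to be cut afterwards.
- Against it here: the auxiliary is stoichiometric and must be obtained as a single C5 epimer. C7' arrives at the ketone oxidation level and C5 at the aldehyde level, so desulfurisation, reductive removal of the menthyloxy group with re-lactonisation, and O-debenzylation would have to follow. Cryogenic organolithium chemistry and sulfur waste are added.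
- Comparison: on structure it is the equal of the chosen plan in bonds and stereocentres of the final skeleton (two and two), but it closes no ring. On mechanism it is the better plan: substrate control replaces an enantioselective photochemical step that extends its precedent, and no selection among four ring bonds is needed. On step economy the chosen plan is better (about nine steps against five), is catalytic in chirality, and brings both benzylic carbons in at the final oxidation level.

Alternative 2: The cuts are C2–O1 and C2–C3, with C2 supplied by carbon monoxide. The homopropargylic alcohol (R)-2-[3-(benzyloxy)-4-methoxybenzyl]-4-[4-(benzyloxy)-3-methoxyphenyl]but-3-yn-1-ol A5 would be carbonylated with PdI2 and PBu3. An alkoxycarbonyl complex of divalent palladium adds syn across the alkyne and protonolysis releases the E-benzylidene lactone A6.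
- In its favour: the ring and C2 are installed in one catalytic step with defined alkene geometry by ordinary organopalladium chemistry. The later alkene hydrogenation can also remove the benzyl ethers and is far more secure than the C–C hydrogenolysis of a cyclobutane; on this point it is better than the chosen plan.
- Against it here: the key step creates no stereocentre, so C4 must be built beforehand in A5 by a separate multistep asymmetric sequence. Internal aryl alkynes are slower substrates than terminal ones. Hydrogenation of A6 should deliver hydrogen to C3 from the face opposite the C4 benzyl group and so favour the cis lactone, which would need a base epimerisation. A toxic gas under pressure is required.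
- Comparison: on structure it forms two bonds and one ring, as the chosen plan does, but no stereocentre against four (two of them lasting). On mechanism it is better understood ground-state catalysis, and it is equal in that C3 is open to thermodynamic correction in both plans. On step economy it is worse, estimated at nine to ten steps.

Alternative 3: The cuts are C3–C4 and a sacrificial C3–C7' bond, a cyclopropane in place of the cyclobutane. The diazo keto ester (E)-3-[3-(benzyloxy)-4-methoxyphenyl]allyl 3-[4-(benzyloxy)-3-methoxyphenyl]-2-diazo-3-oxopropanoate A7 would lose N2 at the divalent cobalt centre of [Co(por*)]. The cobalt-bound carbon radical at C3 adds to C4 of the tethered alkene and the benzylic radical at C7' closes the three-membered ring by substitution at C3, giving the bicyclic keto lactone A8 with lactone and cyclopropane formed together.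
- In its favour: the reaction is intramolecular, so there is no cross-selectivity or regiochemical question (better than the chosen plan). The lactone is closed in the key step (better). The C3–C7' bond is a donor–acceptor cyclopropane bond and should be hydrogenolysed more readily than a cyclobutane bond (better). The E-alkene fixes C4 relative to C7'.
- Against it here: C7 enters as a ketone and must later be reduced to CH2 through a sensitive β-keto lactone. C3 is quaternary in A8 and its final configuration must be set afterwards by thermodynamic protonation. The chiral porphyrin needs a multistep ligand synthesis, a diazo compound must be handled, and hydrogenolysis must choose C3–C7' over C4–C7'.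
- Comparison: the concept is the same as in the chosen plan. On structure the plans are equal in skeletal bonds formed (two), and this one closes two rings against one. On mechanism it is better in the chemoselectivity of ring formation and the ease of scission, and worse in redox economy. On step economy it is roughly equal to slightly longer (estimated seven to eight steps).

Key step: step 4

Assumption: the oxazaborolidine derived from the (S)-diarylprolinol is taken to expose the face of bound 2 that leads to 3R; if the opposite sense is found, the (R)-catalyst is used with no other change.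

Design remarks:
- The all-trans cyclobutane 7, (1R,2S,3S,4R), maps onto the target with ring C1 = lactone C3 (R) and ring C4 = lactone C4 (R).
- The catalyst controls C3 directly; C4 follows from C3 through the trans preference of the first bond formation.
- AlBr3 is kept below the amount of oxazaborolidine.
- The alkene partner 6 is made by one cross-coupling from the catalogue boronate 5.
- The steps after the key step are run as one telescoped operation.

## Route

Step 1
Reactants: 1 methyl (E)-3-(4-hydroxy-3-methoxyphenyl)acrylate (methyl ferulate)
Product: 2 methyl (E)-3-[4-(benzyloxy)-3-methoxyphenyl]acrylate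
Conditions: BnBr (1.1 equiv), K2CO3 (1.5 equiv), acetone, reflux
Reagents that add atoms: benzyl bromide, BrCc1ccccc1
Why: Williamson ether synthesis: the phenoxide formed with K2CO3 displaces bromide from benzyl bromide (SN2), and the enoate and its E geometry are untouched. The benzyl ether removes the acidic proton that would destroy the Lewis acid of step 4.

Step 2
Reactants: 3 5-bromo-2-methoxyphenol
Product: 4 2-(benzyloxy)-4-bromo-1-methoxybenzene
Conditions: BnBr (1.1 equiv), K2CO3 (1.5 equiv), acetone, reflux
Reagents that add atoms: benzyl bromide, BrCc1ccccc1
Why: Williamson ether synthesis on the phenoxide. The bromine is para to methoxy and meta to the new benzyloxy group, so the later coupling places the side chain as in ring C.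

Step 3
Reactants: 4 2-(benzyloxy)-4-bromo-1-methoxybenzene; 5 (E)-tert-butyldimethyl{[3-(4,4,5,5-tetramethyl-1,3,2-dioxaborolan-2-yl)prop-2-en-1-yl]oxy}silane
Product: 6 (E)-{[3-(3-(benzyloxy)-4-methoxyphenyl)prop-2-en-1-yl]oxy}(tert-butyl)dimethylsilane
Conditions: Pd(dppf)Cl2·CH2Cl2 (3 mol%), K2CO3 (3 equiv), 1,4-dioxane–H2O 5:1, 80 °C
Reagents that add atoms: none
Why: Suzuki–Miyaura coupling: oxidative addition of the C–Br bond to zerovalent palladium, base-assisted transmetalation of the alkenylboronate and reductive elimination, all with retention of the E geometry. The silyl and benzyl ethers are stable to aqueous carbonate.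

Step 4
Reactants: 2 methyl (E)-3-[4-(benzyloxy)-3-methoxyphenyl]acrylate; 6 (E)-{[3-(3-(benzyloxy)-4-methoxyphenyl)prop-2-en-1-yl]oxy}(tert-butyl)dimethylsilane
Product: 7 methyl (1R,2S,3S,4R)-2-[4-(benzyloxy)-3-methoxyphenyl]-3-[3-(benzyloxy)-4-methoxyphenyl]-4-({[tert-butyl(dimethyl)silyl]oxy}methyl)cyclobutane-1-carboxylate (all-trans)
Conditions: [Ir(dF(CF3)ppy)2(dtbbpy)]PF6 (1 mol%), (S)-3,3-bis(3,5-dimethylphenyl)-1-(2,4,6-trifluorophenyl)tetrahydro-1H,3H-pyrrolo[1,2-c][1,3,2]oxazaborole (25 mol%), AlBr3 (20 mol%), 6 (3 equiv), CH2Cl2, −78 °C, blue LEDs (450 nm)
Reagents that add atoms: none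
Why: The ester carbonyl of 2 binds the AlBr3-activated oxazaborolidine, and triplet energy transfer from the photoexcited trivalent iridium complex populates the triplet of this bound cinnamate much faster than that of free 2, so the step is a chiral-Lewis-acid-catalysed, triplet-sensitised crossed [2+2] photocycloaddition. The closest known reaction type is this same cycloaddition of cinnamate esters with styrenes; 6 differs only in carrying a silyloxymethyl group on the non-benzylic alkene carbon. The α-carbon of the triplet enoate (C3) attacks the non-benzylic carbon of 6 (C4) to give a triplet 1,4-diradical that is benzylic at C7 and at C7', and after intersystem crossing the two radical centres recombine, so the cyclobutane is closed stepwise by 1,4-diradical recombination at C7–C7' and not by a concerted pericyclic path. C3 is set in the first bond formation by the oxazaborolidine, whose diarylmethyl and B-aryl groups shield one face of the bound s-trans enoate. C4 is set in the same bond formation relative to C3, trans, because the Lewis-acid-bound ester and the silyloxymethyl group avoid each other and a cis diradical should revert to the alkenes faster than it closes; the catalyst reaches C4 only through this relay. C7 and C7' are fixed at ring closure, where each aryl group takes the face opposite to its ring neighbours, and their configuration is of no consequence because both carbons become CH2. The step needs cross- over homo-coupling, secured by selective sensitisation of the bound ester, by 6 having no Lewis-basic carbonyl group and by its use in excess, and it needs head-to-head regiochemistry, secured by the doubly benzylic diradical. AlBr3 is kept below the amount of oxazaborolidine so that no free AlBr3 remains to drive a racemic background reaction or ionise the p-methoxycinnamyl ether.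

Step 5
Reactants: 7 methyl (1R,2S,3S,4R)-2-[4-(benzyloxy)-3-methoxyphenyl]-3-[3-(benzyloxy)-4-methoxyphenyl]-4-({[tert-butyl(dimethyl)silyl]oxy}methyl)cyclobutane-1-carboxylate
Product: 11 (3R,4R)-3-(4-hydroxy-3-methoxybenzyl)-4-(3-hydroxy-4-methoxybenzyl)dihydrofuran-2(3H)-one, via bisphenol cyclobutane 8 (not isolated), via ring-opened silyloxy ester 9 (not isolated), via hydroxy ester 10 (not isolated)
Conditions: H2 (10 bar), Pd(OH)2/C, EtOAc–AcOH 20:1, 45 °C; filter, concentrate; then p-TsOH·H2O (0.2 equiv), MeOH, 23 °C
Reagents that add atoms: none
Why: Heterogeneous palladium hydrogenolysis should first cleave the two aryl benzyl ethers and then the C7–C7' ring bond, the only ring bond that is benzylic at both ends and the one whose cleavage releases the ring strain (benzylic C–C hydrogenolysis of a 1,2-diarylcyclobutane); C3 and C4 are not involved and keep their configuration. Acid-catalysed methanolysis of the primary silyl ether then frees the C5 hydroxyl, which attacks the ester (5-exo-trig lactonisation) under conditions that neither epimerise C3 nor ionise the ring B phenol. An early loss of silicon is harmless, because the trans-disposed hydroxymethyl and ester groups cannot lactonise on the four-membered ring and all intermediates converge on 11.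

## Compound list

1 | methyl (E)-3-(4-hydroxy-3-methoxyphenyl)acrylate (methyl ferulate) | COC(=O)/C=C/c1ccc(O)c(OC)c1 | starting material
2 | methyl (E)-3-[4-(benzyloxy)-3-methoxyphenyl]acrylate | COC(=O)/C=C/c1ccc(OCc2ccccc2)c(OC)c1 | intermediate
3 | 5-bromo-2-methoxyphenol | COc1ccc(Br)cc1O | starting material
4 | 2-(benzyloxy)-4-bromo-1-methoxybenzene | COc1ccc(Br)cc1OCc1ccccc1 | intermediate
5 | (E)-tert-butyldimethyl{[3-(4,4,5,5-tetramethyl-1,3,2-dioxaborolan-2-yl)prop-2-en-1-yl]oxy}silane | CC(C)(C)[Si](C)(C)OC/C=C/B1OC(C)(C)C(C)(C)O1 | starting material
6 | (E)-{[3-(3-(benzyloxy)-4-methoxyphenyl)prop-2-en-1-yl]oxy}(tert-butyl)dimethylsilane | COc1ccc(/C=C/CO[Si](C)(C)C(C)(C)C)cc1OCc1ccccc1 | intermediate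
7 | methyl (1R,2S,3S,4R)-2-[4-(benzyloxy)-3-methoxyphenyl]-3-[3-(benzyloxy)-4-methoxyphenyl]-4-({[tert-butyl(dimethyl)silyl]oxy}methyl)cyclobutane-1-carboxylate | COc1ccc(cc1OCc1ccccc1)[C@@H]2[C@@H](CO[Si](C)(C)C(C)(C)C)[C@H](C(=O)OC)[C@H]2c3ccc(OCc4ccccc4)c(OC)c3 | intermediate
8 | methyl (1R,2S,3S,4R)-4-({[tert-butyl(dimethyl)silyl]oxy}methyl)-2-(4-hydroxy-3-methoxyphenyl)-3-(3-hydroxy-4-methoxyphenyl)cyclobutane-1-carboxylate | COc1ccc(cc1O)[C@@H]2[C@@H](CO[Si](C)(C)C(C)(C)C)[C@H](C(=O)OC)[C@H]2c3ccc(O)c(OC)c3 | intermediate
9 | methyl (2R,3R)-4-{[tert-butyl(dimethyl)silyl]oxy}-2-(4-hydroxy-3-methoxybenzyl)-3-(3-hydroxy-4-methoxybenzyl)butanoate | COc1ccc(cc1O)C[C@@H](CO[Si](C)(C)C(C)(C)C)[C@H](C(=O)OC)Cc2ccc(O)c(OC)c2 | intermediate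
10 | methyl (2R,3R)-4-hydroxy-2-(4-hydroxy-3-methoxybenzyl)-3-(3-hydroxy-4-methoxybenzyl)butanoate | COc1ccc(cc1O)C[C@@H](CO)[C@H](C(=O)OC)Cc2ccc(O)c(OC)c2 | intermediate
11 | (3R,4R)-3-(4-hydroxy-3-methoxybenzyl)-4-(3-hydroxy-4-methoxybenzyl)dihydrofuran-2(3H)-one | COc1ccc(C[C@H]2COC(=O)[C@@H]2Cc2ccc(O)c(OC)c2)cc1O | target

## Step count and least certain steps

Total step count: 5. Longest linear sequence: 4 steps (3 → 4 → 6 → 7 → 11).

Step 4 (key step). The most likely failure is loss of selectivity in the excitation event. The iridium sensitiser may transfer energy or an electron to the electron-rich alkene 6 itself, whose triplet energy lies close to that of the sensitiser and whose oxidation potential is low. That would lead to E/Z isomerisation and homodimerisation of 6 and to a cross-addition outside the chiral pocket, lowering the enantiomeric purity. The relay from C3 to C4 may also be incomplete, and the Lewis acid may ionise the p-methoxycinnamyl C–O bond. Any adduct that is cis at C3/C4 must be separated as a diastereomer (at 7 or at the lactone stage) and must never meet base, since epimerisation at C3 would turn it into the enantiomer of 11. A sensitiser of lower triplet energy would be the first adjustment of conditions.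

The fallback sets out from 2 and comes back at 7. It replaces the monodentate ester and the external sensitiser by a chelating acyl group on a chiral-at-metal Lewis acid that is itself the chromophore:
- Saponification of 2 (LiOH, THF–H2O, then HCl) should give (E)-3-[4-(benzyloxy)-3-methoxyphenyl]acrylic acid F1.
- Condensation with 3,5-dimethylpyrazole (DCC, DMAP cat., CH2Cl2) should give (E)-3-[4-(benzyloxy)-3-methoxyphenyl]-1-(3,5-dimethyl-1H-pyrazol-1-yl)prop-2-en-1-one F2.
- F2 binds through N and O to one antipode of [Rh(C^N)2(MeCN)2]PF6 (C^N = cyclometalated 5-tert-butyl-2-phenylbenzothiazole, trivalent rhodium). Only this bound enone absorbs blue light, so no free sensitiser is present to excite or oxidise 6. Its excited state should add to 6 in the known visible-light [2+2] of rhodium-bound N-acylpyrazoles to give [(1R,2S,3S,4R)-2-[4-(benzyloxy)-3-methoxyphenyl]-3-[3-(benzyloxy)-4-methoxyphenyl]-4-({[tert-butyl(dimethyl)silyl]oxy}methyl)cyclobutyl](3,5-dimethyl-1H-pyrazol-1-yl)methanone F3.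
- Methanolysis of the activated amide (MeOH, DMAP, 40 °C) returns 7.

Step 5. The most likely failure is arrest of the hydrogenolysis after O-debenzylation, because an all-trans 1,2-diarylcyclobutane adsorbs poorly on palladium. Cleavage of a ring bond that is benzylic at one end only (C3–C7 or C4–C7') is the other possibility. Higher pressure, or Raney Ni in ethanol, would be tried first.

The fallback sets out from 7 and comes back at 11. It exchanges surface hydrogenolysis for electron-transfer scission, for which the ester must first be made irreducible:
- LiOH (THF–MeOH–H2O), then acidification, should give (1R,2S,3S,4R)-2-[4-(benzyloxy)-3-methoxyphenyl]-3-[3-(benzyloxy)-4-methoxyphenyl]-4-({[tert-butyl(dimethyl)silyl]oxy}methyl)cyclobutane-1-carboxylic acid F4. The base is applied while the ring B phenol is still benzylated, so no quinone methide can form.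
- Li in liquid NH3–THF (−78 to −33 °C, no alcohol, NH4Cl quench) leaves the lithium carboxylate alone, cleaves the benzyl ethers and should fragment the radical anion of the diarylcyclobutane at the strained C7–C7' bond. Protonation of the benzylic carbanions gives (2R,3R)-4-{[tert-butyl(dimethyl)silyl]oxy}-2-(4-hydroxy-3-methoxybenzyl)-3-(3-hydroxy-4-methoxybenzyl)butanoic acid F5. Solvated electrons are specified rather than an arene radical anion, because the lithium phenoxides formed on debenzylation are poorer electron acceptors than the ethers.
- Aqueous HCl in THF removes silicon to give (2R,3R)-4-hydroxy-2-(4-hydroxy-3-methoxybenzyl)-3-(3-hydroxy-4-methoxybenzyl)butanoic acid F6, which lactonises to 11.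

Step 3. The most likely failure is protodeboronation of the alkenylboronate, or partial loss of the silyl group, under aqueous base at 80 °C, which would lower conversion of 4.

The fallback sets out from 4 and comes back at 6. It builds the side chain at the ester oxidation level:
- Heck reaction of 4 with methyl acrylate (Pd(OAc)2, P(o-tol)3, Et3N, DMF, 100 °C) should give methyl (E)-3-[3-(benzyloxy)-4-methoxyphenyl]acrylate F7.
- 1,2-Reduction with i-Bu2AlH (CH2Cl2, −78 °C) should give (E)-3-[3-(benzyloxy)-4-methoxyphenyl]prop-2-en-1-ol F8.
- Silylation (TBSCl, imidazole, DMF) returns 6.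

## Further compounds

F1 | step 4 | (E)-3-[4-(benzyloxy)-3-methoxyphenyl]acrylic acid | COc1cc(/C=C/C(=O)O)ccc1OCc1ccccc1
F2 | step 4 | (E)-3-[4-(benzyloxy)-3-methoxyphenyl]-1-(3,5-dimethyl-1H-pyrazol-1-yl)prop-2-en-1-one | COc1cc(/C=C/C(=O)n2nc(C)cc2C)ccc1OCc1ccccc1
F3 | step 4 | [(1R,2S,3S,4R)-2-[4-(benzyloxy)-3-methoxyphenyl]-3-[3-(benzyloxy)-4-methoxyphenyl]-4-({[tert-butyl(dimethyl)silyl]oxy}methyl)cyclobutyl](3,5-dimethyl-1H-pyrazol-1-yl)methanone | COc1ccc(cc1OCc1ccccc1)[C@@H]2[C@@H](CO[Si](C)(C)C(C)(C)C)[C@H](C(=O)n3nc(C)cc3C)[C@H]2c4ccc(OCc5ccccc5)c(OC)c4
F4 | step 5 | (1R,2S,3S,4R)-2-[4-(benzyloxy)-3-methoxyphenyl]-3-[3-(benzyloxy)-4-methoxyphenyl]-4-({[tert-butyl(dimethyl)silyl]oxy}methyl)cyclobutane-1-carboxylic acid | COc1ccc(cc1OCc1ccccc1)[C@@H]2[C@@H](CO[Si](C)(C)C(C)(C)C)[C@H](C(=O)O)[C@H]2c3ccc(OCc4ccccc4)c(OC)c3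
F5 | step 5 | (2R,3R)-4-{[tert-butyl(dimethyl)silyl]oxy}-2-(4-hydroxy-3-methoxybenzyl)-3-(3-hydroxy-4-methoxybenzyl)butanoic acid | COc1ccc(cc1O)C[C@@H](CO[Si](C)(C)C(C)(C)C)[C@H](C(=O)O)Cc2ccc(O)c(OC)c2
F6 | step 5 | (2R,3R)-4-hydroxy-2-(4-hydroxy-3-methoxybenzyl)-3-(3-hydroxy-4-methoxybenzyl)butanoic acid | COc1ccc(cc1O)C[C@@H](CO)[C@H](C(=O)O)Cc2ccc(O)c(OC)c2
F7 | step 3 | methyl (E)-3-[3-(benzyloxy)-4-methoxyphenyl]acrylate | COC(=O)/C=C/c1ccc(OC)c(OCc2ccccc2)c1
F8 | step 3 | (E)-3-[3-(benzyloxy)-4-methoxyphenyl]prop-2-en-1-ol | COc1ccc(/C=C/CO)cc1OCc1ccccc1
A1 | alternative 1 | (5R)-5-{[(1R,2S,5R)-2-isopropyl-5-methylcyclohexyl]oxy}furan-2(5H)-one | O=C1C=C[C@H](O[C@@H]2C[C@H](C)CC[C@H]2C(C)C)O1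
A2 | alternative 1 | [3-(benzyloxy)-4-methoxyphenyl]bis(phenylsulfanyl)methane | COc1ccc(cc1OCc1ccccc1)C(Sc1ccccc1)Sc1ccccc1
A3 | alternative 1 | 4-(benzyloxy)-3-methoxybenzyl bromide | COc1cc(CBr)ccc1OCc1ccccc1
A4 | alternative 1 | (3R,4R,5R)-3-[4-(benzyloxy)-3-methoxybenzyl]-4-{[3-(benzyloxy)-4-methoxyphenyl]bis(phenylsulfanyl)methyl}-5-{[(1R,2S,5R)-2-isopropyl-5-methylcyclohexyl]oxy}dihydrofuran-2(3H)-one | COc1ccc(cc1OCc1ccccc1)C(Sc1ccccc1)(Sc1ccccc1)[C@H]2[C@H](O[C@@H]3C[C@H](C)CC[C@H]3C(C)C)OC(=O)[C@@H]2Cc2ccc(OCc3ccccc3)c(OC)c2
A5 | alternative 2 | (R)-2-[3-(benzyloxy)-4-methoxybenzyl]-4-[4-(benzyloxy)-3-methoxyphenyl]but-3-yn-1-ol | COc1ccc(C[C@@H](CO)C#Cc2ccc(OCc3ccccc3)c(OC)c2)cc1OCc1ccccc1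
A6 | alternative 2 | (R,E)-3-[4-(benzyloxy)-3-methoxybenzylidene]-4-[3-(benzyloxy)-4-methoxybenzyl]dihydrofuran-2(3H)-one | COc1ccc(C[C@H]2COC(=O)/C2=C/c2ccc(OCc3ccccc3)c(OC)c2)cc1OCc1ccccc1
A7 | alternative 3 | (E)-3-[3-(benzyloxy)-4-methoxyphenyl]allyl 3-[4-(benzyloxy)-3-methoxyphenyl]-2-diazo-3-oxopropanoate | COc1ccc(/C=C/COC(=O)C(=[N+]=[N-])C(=O)c2ccc(OCc3ccccc3)c(OC)c2)cc1OCc1ccccc1
A8 | alternative 3 | (1S,5R,6S)-1-[4-(benzyloxy)-3-methoxybenzoyl]-6-[3-(benzyloxy)-4-methoxyphenyl]-3-oxabicyclo[3.1.0]hexan-2-one (6-exo-aryl) | COc1ccc(cc1OCc1ccccc1)[C@@H]3[C@H]2COC(=O)[C@]23C(=O)c1ccc(OCc2ccccc2)c(OC)c1
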